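**Plan**

- Retrosynthesis: the gallate esters are cut one at a time (O5 on benzyl quinate, then O4 and O3 on the quinide lactone). The C3/C4 cis-diol goes back to a C3=C4 alkene in the quinide lactone, and the ring bonds C1–C6 and C4–C5 (quinic acid numbering) are cut together by a retro-Diels–Alder reaction to a 2-pyrone and methyl vinyl ketone.
- Enabling feature: in the cyclohexane ring, C1 (carrying OH and CO2H) and C4 are 1,4-related with C2–C3 between them. C1–C2–C3–C4 is therefore the diene C6–C5–C4–C3 of ethyl 3-hydroxy-2-pyrone-6-carboxylate (ring O = C1–O, 6-ester = C1 carboxyl), and C6–C5 is a vinyl unit.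
- Ring order forward: mucic acid gives the pyrone; the [4+2] step builds the carbocycle inside a 2-oxabicyclo[2.2.2]octene; Baeyer–Villiger oxidation turns the acetyl helper into the C5 oxygen.
- The pyrone lactone bridge is then exchanged for the quinide lactone (6-oxabicyclo[3.2.1]octane), the helper carbonyl carbon leaves as CO2, and the enone is transposed to the C3=C4 alkene and dihydroxylated.
- Stereochemistry: the catalyst-controlled endo cycloaddition sets C1 and C5 (absolute); C3 and C4 come from exo-face dihydroxylation of the rigid lactone.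
- End game: the rigid quinide offers its hydroxyls one by one, so O3 and then O4 are galloylated on the lactone, the lactone is exchanged for a benzyl ester, O5 is galloylated, and global hydrogenolysis follows.

Key step: step 3

Remark: which of the two pseudoenantiomeric cinchona catalysts gives the required (1R,4S,8R) adduct must be settled by experiment; the route is written for the one that does. For compounds 15 to 18 the locants are those of quinic acid (C1 carries OH and the carboxyl, C5 carries the oxygen that closes the lactone), and all ring stereocenters are those of 13.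

**Route**

Step 1
Reactants: 1 mucic acid (galactaric acid)
Product: 2 3-(acetyloxy)-2-oxo-2H-pyran-6-carboxylic acid
Conditions: Ac2O, NaOAc, 100 °C; then aq. HCl
Reagents that add atoms: acetic anhydride, CC(=O)OC(C)=O
Why: Acetic anhydride-driven triple dehydration and lactonization of an aldaric acid is the known entry to 3-acyloxy-2-pyrone-6-carboxylates; all sugar stereocenters are erased, so the meso acid serves as a cheap flat heteroarene precursor.

Step 2
Reactants: 2 3-(acetyloxy)-2-oxo-2H-pyran-6-carboxylic acid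
Product: 3 ethyl 3-hydroxy-2-oxo-2H-pyran-6-carboxylate
Conditions: EtOH, HCl (from AcCl), reflux
Reagents that add atoms: ethanol, CCO
Why: Fischer esterification with concurrent ethanolysis of the enol acetate should give the ester and free the acidic 3-OH that the base catalyst needs in step 3.

Step 3
Reactants: 3 ethyl 3-hydroxy-2-oxo-2H-pyran-6-carboxylate; 4 methyl vinyl ketone
Product: 5 ethyl (1R,4S,8R)-8-acetyl-4-hydroxy-3-oxo-2-oxabicyclo[2.2.2]oct-5-ene-1-carboxylate (acetyl endo, syn to the C5=C6 bridge)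
Conditions: 9-O-benzylcupreidine or 9-O-benzylcupreine (10 mol %, the pseudoenantiomer giving the drawn configuration), EtOAc, 0 °C to rt
Reagents that add atoms: none
Why: The quinuclidine base deprotonates the 3-OH, and the hydrogen-bonded 3-oxidopyrone (diene C3=C4–C5=C6) should add the enone in a normal-demand, strongly asynchronous Diels–Alder reaction (Michael–aldol limit), forming pyrone C6–CH2 first and pyrone C3–CH(Ac) second. The closest known reaction type is the amine- and cinchona-base-catalysed Diels–Alder reaction of 3-hydroxy-2-pyrones with enones and acrylates. The carbocycle is closed by an intermolecular suprafacial [4+2] cycloaddition and is formed as the boat of a 2-oxabicyclo[2.2.2]oct-5-ene whose lactone bridge ties C1 to C4. The bridgeheads C1 and C4 follow from addition to one face of the flat pyrone, chosen by the chiral ion pair, and C8 follows from the endo rule, helped by the hydrogen bond from the catalyst 6'-OH to the acetyl group. The step needs regioselectivity (CH2 to the ester-bearing pyrone C6), secured because the 3-oxido group makes C6 the nucleophilic terminus and leaves C3 as the electrophilic keto carbon; it also needs endo and enantiofacial selectivity, which rest on the catalyst.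

Step 4
Reactants: 5 ethyl (1R,4S,8R)-8-acetyl-4-hydroxy-3-oxo-2-oxabicyclo[2.2.2]oct-5-ene-1-carboxylate
Product: 6 ethyl (1R,4S,8R)-8-(acetyloxy)-4-hydroxy-3-oxo-2-oxabicyclo[2.2.2]oct-5-ene-1-carboxylate
Conditions: mCPBA, NaHCO3, CH2Cl2, rt
Reagents that add atoms: 3-chloroperbenzoic acid, OOC(=O)c1cccc(Cl)c1
Why: In the Baeyer–Villiger oxidation the secondary ring carbon should migrate in preference to methyl with retention, so the endo acetyl becomes the endo acetate (the future C5 oxygen); the bridged alkene, flanked by two acceptor-substituted bridgeheads, should be epoxidized only slowly.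

Step 5
Reactants: 6 ethyl (1R,4S,8R)-8-(acetyloxy)-4-hydroxy-3-oxo-2-oxabicyclo[2.2.2]oct-5-ene-1-carboxylate
Product: 8 (1R,4S,5R)-1,4-dihydroxy-7-oxo-6-oxabicyclo[3.2.1]oct-2-ene-4-carboxylic acid, via trihydroxy diacid 7 (not isolated)
Conditions: LiOH, THF/H2O, 0 °C to rt; HCl to pH 1; then TsOH (cat.), MeCN, 60 °C
Reagents that add atoms: lithium hydroxide, [Li+].[OH-]; water, O
Why: Saponification (acyl–oxygen cleavage, all stereocenters retained) frees both carboxyl groups and the secondary hydroxyl; on acid treatment the only secondary hydroxyl that is cis-1,3 to a carboxyl should close the quinide-type γ-lactone, which masks the C1 α-hydroxy acid and leaves the helper α-hydroxy acid free.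

Step 6
Reactants: 8 (1R,4S,5R)-1,4-dihydroxy-7-oxo-6-oxabicyclo[3.2.1]oct-2-ene-4-carboxylic acid
Product: 9 (1R,5R)-1-hydroxy-6-oxabicyclo[3.2.1]oct-2-ene-4,7-dione
Conditions: Pb(OAc)4, MeCN, 0 °C to rt
Reagents that add atoms: none
Why: Oxidative decarboxylation of a tertiary α-hydroxy acid with Pb(OAc)4 should expel the helper carbon (the former pyrone C2) as CO2 and leave a conjugated enone; the C1 hydroxyl is safe because its carboxyl is tied up in the lactone.

Step 7
Reactants: 9 (1R,5R)-1-hydroxy-6-oxabicyclo[3.2.1]oct-2-ene-4,7-dione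
Product: 10 N'-[(1R,5R)-1-hydroxy-7-oxo-6-oxabicyclo[3.2.1]oct-2-en-4-ylidene]-4-methylbenzenesulfonohydrazide
Conditions: TsNHNH2, EtOH, AcOH (cat.), rt
Reagents that add atoms: 4-methylbenzenesulfonohydrazide, Cc1ccc(cc1)S(=O)(=O)NN
Why: Acid-catalysed condensation of the enone carbonyl with tosylhydrazide should give the α,β-unsaturated tosylhydrazone without touching the lactone.

Step 8
Reactants: 10 N'-[(1R,5R)-1-hydroxy-7-oxo-6-oxabicyclo[3.2.1]oct-2-en-4-ylidene]-4-methylbenzenesulfonohydrazide
Product: 12 (1S,5R)-1-hydroxy-6-oxabicyclo[3.2.1]oct-3-en-7-one, via allylic diazene 11 (not isolated)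
Conditions: catecholborane, CHCl3, 0 °C; then NaOAc·3H2O, reflux
Reagents that add atoms: none
Why: 1,2-Hydride delivery to the C=N bond, loss of sulfinate and retro-ene loss of N2 from the allylic diazene should move the double bond to C3=C4 and leave C2 as CH2 (the alkene-transposing variant of the Wolff–Kishner reduction of enone tosylhydrazones); the helper oxygen of the pyrone 3-OH is removed here.

Step 9
Reactants: 12 (1S,5R)-1-hydroxy-6-oxabicyclo[3.2.1]oct-3-en-7-one
Product: 13 (1S,3R,4R,5R)-1,3,4-trihydroxy-6-oxabicyclo[3.2.1]octan-7-one (quinide)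
Conditions: OsO4 (cat.), NMO, acetone/H2O, rt
Reagents that add atoms: osmium tetroxide, O=[Os](=O)(=O)=O; N-methylmorpholine N-oxide, C[N+]1([O-])CCOCC1
Why: Catalytic cis-dihydroxylation should occur on the exo face, anti to the lactone bridge that lies under the six-membered ring, which places both new hydroxyls cis to each other and trans to the C5 oxygen, as in quinide.

Step 10
Reactants: 13 quinide; 14 3,4,5-tris(benzyloxy)benzoyl chloride
Product: 15 3-O-[3,4,5-tris(benzyloxy)benzoyl]quinide (13 esterified at the equatorial C3 hydroxyl)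
Conditions: 14 (1.05 equiv), pyridine, CH2Cl2, -20 °C to 0 °C
Reagents that add atoms: none
Why: On the rigid lactone the equatorial C3 hydroxyl should be acylated ahead of the axial C4 hydroxyl next to the bridgehead and of the tertiary C1 hydroxyl, as in the known O3-selective silylation and acylation of quinide (nucleophilic acyl substitution, no stereocenter touched).

Step 11
Reactants: 15 3-O-[3,4,5-tris(benzyloxy)benzoyl]quinide; 14 3,4,5-tris(benzyloxy)benzoyl chloride
Product: 16 3,4-bis-O-[3,4,5-tris(benzyloxy)benzoyl]quinide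
Conditions: 14 (1.2 equiv), pyridine, DMAP (cat.), CH2Cl2, 0 °C to rt
Reagents that add atoms: none
Why: DMAP-catalysed acylation should now take the only remaining secondary hydroxyl, the axial one at C4, while the tertiary C1 hydroxyl next to the lactone carbonyl stays free under stoichiometric control; any O4 mono-ester carried over from step 10 would converge on the same diester.

Step 12
Reactants: 16 3,4-bis-O-[3,4,5-tris(benzyloxy)benzoyl]quinide
Product: 18 benzyl 3,4-bis-O-[3,4,5-tris(benzyloxy)benzoyl]quinate, via hydroxy acid 17 (not isolated)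
Conditions: 2 M aq. HCl, THF, 40 °C; extractive work-up; then BnBr, KHCO3, DMF, rt
Reagents that add atoms: water, O; benzyl bromide, BrCc1ccccc1
Why: Acid-catalysed hydrolysis (acyl–oxygen cleavage, so C5 keeps its configuration) should open the strained bicyclic γ-lactone well before the hindered, electron-rich aryl esters react, as in the acid hydrolysis of acylated quinides to acylquinic acids, and the carboxylic acid is then O-benzylated by carboxylate alkylation under bicarbonate conditions too mild to touch the hydroxyls.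

Step 13
Reactants: 18 benzyl 3,4-bis-O-[3,4,5-tris(benzyloxy)benzoyl]quinate; 14 3,4,5-tris(benzyloxy)benzoyl chloride
Product: 19 benzyl (1S,3R,4S,5R)-1-hydroxy-3,4,5-tris{[3,4,5-tris(benzyloxy)benzoyl]oxy}cyclohexane-1-carboxylate
Conditions: 14 (1.3 equiv), pyridine, DMAP (cat.), CH2Cl2, 0 °C to rt
Reagents that add atoms: none
Why: Only one secondary hydroxyl, the equatorial one at C5, is left, so DMAP-catalysed acylation should complete the tri-ester while the hindered tertiary C1 hydroxyl next to the ester stays free; an acyl shift between O4 and O5 during step 12 would lead to the same product.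

Step 14
Reactants: 19 benzyl (1S,3R,4S,5R)-1-hydroxy-3,4,5-tris{[3,4,5-tris(benzyloxy)benzoyl]oxy}cyclohexane-1-carboxylate
Product: 20 (1S,3R,4S,5R)-1-hydroxy-3,4,5-tris[(3,4,5-trihydroxybenzoyl)oxy]cyclohexane-1-carboxylic acid (3,4,5-tri-O-galloylquinic acid)
Conditions: H2 (1 atm), Pd/C, THF/MeOH, rt
Reagents that add atoms: none
Why: Hydrogenolysis should cleave the nine aryl benzyl ethers and the benzyl ester in one operation under neutral conditions that leave the gallate esters and all stereocenters untouched.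

**Compound list**

1 | mucic acid (galactaric acid, meso) | OC(=O)[C@@H](O)[C@H](O)[C@H](O)[C@@H](O)C(=O)O | starting material
2 | 3-(acetyloxy)-2-oxo-2H-pyran-6-carboxylic acid | CC(=O)OC1=CC=C(C(=O)O)OC1=O | intermediate
3 | ethyl 3-hydroxy-2-oxo-2H-pyran-6-carboxylate | CCOC(=O)C1=CC=C(O)C(=O)O1 | intermediate
4 | methyl vinyl ketone | CC(=O)C=C | starting material
5 | ethyl (1R,4S,8R)-8-acetyl-4-hydroxy-3-oxo-2-oxabicyclo[2.2.2]oct-5-ene-1-carboxylate | CC(=O)[C@@H]1C[C@]2(C(=O)OCC)C=C[C@@]1(O)C(=O)O2 | intermediate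
6 | ethyl (1R,4S,8R)-8-(acetyloxy)-4-hydroxy-3-oxo-2-oxabicyclo[2.2.2]oct-5-ene-1-carboxylate | CC(=O)O[C@@H]1C[C@]2(C(=O)OCC)C=C[C@@]1(O)C(=O)O2 | intermediate
7 | (1R,4S,5R)-1,4,5-trihydroxycyclohex-2-ene-1,4-dicarboxylic acid | O[C@@H]1C[C@](O)(C(=O)O)C=C[C@@]1(O)C(=O)O | intermediate (not isolated)
8 | (1R,4S,5R)-1,4-dihydroxy-7-oxo-6-oxabicyclo[3.2.1]oct-2-ene-4-carboxylic acid | O=C1O[C@@H]2C[C@@]1(O)C=C[C@@]2(O)C(=O)O | intermediate
9 | (1R,5R)-1-hydroxy-6-oxabicyclo[3.2.1]oct-2-ene-4,7-dione | O=C1O[C@@H]2C[C@@]1(O)C=CC2=O | intermediate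
10 | N'-[(1R,5R)-1-hydroxy-7-oxo-6-oxabicyclo[3.2.1]oct-2-en-4-ylidene]-4-methylbenzenesulfonohydrazide | O=C1O[C@@H]2C[C@@]1(O)C=CC2=NNS(=O)(=O)c1ccc(C)cc1 | intermediate
11 | (1R,5R)-4-diazenyl-1-hydroxy-6-oxabicyclo[3.2.1]oct-2-en-7-one (C4 configuration not controlled and of no consequence) | O=C1O[C@@H]2C[C@@]1(O)C=CC2N=N | intermediate (not isolated)
12 | (1S,5R)-1-hydroxy-6-oxabicyclo[3.2.1]oct-3-en-7-one | O=C1O[C@@H]2C[C@@]1(O)CC=C2 | intermediate
13 | (1S,3R,4R,5R)-1,3,4-trihydroxy-6-oxabicyclo[3.2.1]octan-7-one (quinide) | O=C1O[C@@H]2C[C@@]1(O)C[C@@H](O)[C@H]2O | intermediate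
14 | 3,4,5-tris(benzyloxy)benzoyl chloride | O=C(Cl)c1cc(OCc2ccccc2)c(OCc2ccccc2)c(OCc2ccccc2)c1 | starting material
15 | 3-O-[3,4,5-tris(benzyloxy)benzoyl]quinide (13 esterified at the equatorial C3 hydroxyl; free 1-OH and 4-OH) | O=C1O[C@@H]2C[C@@]1(O)C[C@@H](OC(=O)c1cc(OCc3ccccc3)c(OCc3ccccc3)c(OCc3ccccc3)c1)[C@H]2O | intermediate
16 | 3,4-bis-O-[3,4,5-tris(benzyloxy)benzoyl]quinide (13 esterified at both secondary hydroxyls; free 1-OH) | O=C1O[C@@H]2C[C@@]1(O)C[C@@H](OC(=O)c1cc(OCc3ccccc3)c(OCc3ccccc3)c(OCc3ccccc3)c1)[C@H]2OC(=O)c1cc(OCc2ccccc2)c(OCc2ccccc2)c(OCc2ccccc2)c1 | intermediate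
17 | 3,4-bis-O-[3,4,5-tris(benzyloxy)benzoyl]quinic acid (free 1-OH, 5-OH and carboxyl) | O[C@@H]1C[C@](O)(C(=O)O)C[C@@H](OC(=O)c2cc(OCc3ccccc3)c(OCc3ccccc3)c(OCc3ccccc3)c2)[C@H]1OC(=O)c1cc(OCc2ccccc2)c(OCc2ccccc2)c(OCc2ccccc2)c1 | intermediate (not isolated)
18 | benzyl 3,4-bis-O-[3,4,5-tris(benzyloxy)benzoyl]quinate (free 1-OH and 5-OH) | O[C@@H]1C[C@](O)(C(=O)OCc2ccccc2)C[C@@H](OC(=O)c2cc(OCc3ccccc3)c(OCc3ccccc3)c(OCc3ccccc3)c2)[C@H]1OC(=O)c1cc(OCc2ccccc2)c(OCc2ccccc2)c(OCc2ccccc2)c1 | intermediate
19 | benzyl (1S,3R,4S,5R)-1-hydroxy-3,4,5-tris{[3,4,5-tris(benzyloxy)benzoyl]oxy}cyclohexane-1-carboxylate | O=C(O[C@@H]1C[C@](O)(C(=O)OCc2ccccc2)C[C@@H](OC(=O)c2cc(OCc3ccccc3)c(OCc3ccccc3)c(OCc3ccccc3)c2)[C@H]1OC(=O)c1cc(OCc2ccccc2)c(OCc2ccccc2)c(OCc2ccccc2)c1)c1cc(OCc2ccccc2)c(OCc2ccccc2)c(OCc2ccccc2)c1 | intermediate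
20 | (1S,3R,4S,5R)-1-hydroxy-3,4,5-tris[(3,4,5-trihydroxybenzoyl)oxy]cyclohexane-1-carboxylic acid | O=C(O[C@@H]1C[C@](O)(C(=O)O)C[C@@H](OC(=O)c2cc(O)c(O)c(O)c2)[C@H]1OC(=O)c1cc(O)c(O)c(O)c1)c1cc(O)c(O)c(O)c1 | target

**Step count**

Total steps: 14. Longest linear sequence: 14 steps (1 to 20).

**Steps most likely to fail**

Step 3. The ion pair may be too loosely organized to give useful facial or endo selectivity, and conjugate addition at pyrone C4 without ring closure may compete. Fallback by auxiliary control and diastereomer separation, setting out from 2: Fischer esterification with (1R,2S,5R)-menthol (TsOH, toluene, water removal; the enol acetate is lost as menthyl acetate) should give (1R,2S,5R)-5-methyl-2-(propan-2-yl)cyclohexyl 3-hydroxy-2-oxo-2H-pyran-6-carboxylate F1. Its Et3N-catalysed cycloaddition with 4 should give endo adducts as two diastereomers, from which menthyl (1R,4S,8R)-8-acetyl-4-hydroxy-3-oxo-2-oxabicyclo[2.2.2]oct-5-ene-1-carboxylate F2 is separated by crystallization or chromatography. Peracid oxidation as in step 4 gives the corresponding 8-acetate F3, and saponification with lactonization as in step 5 releases menthol and rejoins the route at 8.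

Step 4. Oxygen insertion into the deactivated methyl ketone may be slower than epoxidation of the bridged alkene. Fallback that changes the migrating substrate, setting out from 3: the cycloaddition of step 3 is run with acrolein in place of 4 to give ethyl (1R,4S,8R)-8-formyl-4-hydroxy-3-oxo-2-oxabicyclo[2.2.2]oct-5-ene-1-carboxylate F4. The α-branched aldehyde should undergo peracid oxidation to the formate much faster than the ketone (mCPBA, CH2Cl2, 0 °C), giving ethyl (1R,4S,8R)-8-(formyloxy)-4-hydroxy-3-oxo-2-oxabicyclo[2.2.2]oct-5-ene-1-carboxylate F5. Saponification and lactonization as in step 5 rejoin the route at 8.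

Step 12. Hydrolysis of the lactone may stop at an unfavourable equilibrium or be accompanied by cleavage of an aryl ester, and the hydroxy acid may close back to the lactone during work-up. Fallback that opens the lactone before any ester is present, setting out from 13: base-catalysed transesterification in benzyl alcohol (BnOH, BnONa cat., rt) should give benzyl (1S,3R,4S,5R)-1,3,4,5-tetrahydroxycyclohexane-1-carboxylate F6. Exhaustive acylation of its three secondary hydroxyls with three equivalents of 14 (pyridine, DMAP, CH2Cl2, 0 °C to rt) rejoins the route at 19. This shorter path is held in reserve because its last acylation must be forced at a hydroxyl flanked by two gallates on a flexible ring, where acylation of the tertiary hydroxyl begins to compete.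

**Further compounds**

F1 | step 3 | (1R,2S,5R)-5-methyl-2-(propan-2-yl)cyclohexyl 3-hydroxy-2-oxo-2H-pyran-6-carboxylate | CC(C)[C@@H]1CC[C@@H](C)C[C@H]1OC(=O)C1=CC=C(O)C(=O)O1
F2 | step 3 | (1R,2S,5R)-5-methyl-2-(propan-2-yl)cyclohexyl (1R,4S,8R)-8-acetyl-4-hydroxy-3-oxo-2-oxabicyclo[2.2.2]oct-5-ene-1-carboxylate | CC(=O)[C@@H]1C[C@]2(C(=O)O[C@@H]3C[C@H](C)CC[C@H]3C(C)C)C=C[C@@]1(O)C(=O)O2
F3 | step 3 | (1R,2S,5R)-5-methyl-2-(propan-2-yl)cyclohexyl (1R,4S,8R)-8-(acetyloxy)-4-hydroxy-3-oxo-2-oxabicyclo[2.2.2]oct-5-ene-1-carboxylate | CC(=O)O[C@@H]1C[C@]2(C(=O)O[C@@H]3C[C@H](C)CC[C@H]3C(C)C)C=C[C@@]1(O)C(=O)O2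
F4 | step 4 | ethyl (1R,4S,8R)-8-formyl-4-hydroxy-3-oxo-2-oxabicyclo[2.2.2]oct-5-ene-1-carboxylate | O=C[C@@H]1C[C@]2(C(=O)OCC)C=C[C@@]1(O)C(=O)O2
F5 | step 4 | ethyl (1R,4S,8R)-8-(formyloxy)-4-hydroxy-3-oxo-2-oxabicyclo[2.2.2]oct-5-ene-1-carboxylate | O=CO[C@@H]1C[C@]2(C(=O)OCC)C=C[C@@]1(O)C(=O)O2
F6 | step 12 | benzyl (1S,3R,4S,5R)-1,3,4,5-tetrahydroxycyclohexane-1-carboxylate (benzyl quinate) | O[C@@H]1C[C@](O)(C(=O)OCc2ccccc2)C[C@@H](O)[C@H]1O
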